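Per minute is the unit of the number carried here: the rate constant k at which double product goes over to over-reaction product. The maple flask, closed and stirred, gives a reading of it. Between 15.0 min and 40.0 min over-reaction product rose by 9.1 percentage points while double product read a mean of 6.33%. Replacing that curve by its mean gives the reading k = 0.0575 /min, and the two end readings carry a scatter of 15.5% in it. Over 1.0 h, k times the time gives 3.45; this is the loss number Λ, a Damköhler number.

| flask | substrate | reagent | remark | time |
|---|---|---|---|---|
| maple | 0.25 M | 0.25 M | run made earlier |  |
| birch | 0.25 M | 0.50 M | run made earlier |  |
| autumn | 0.25 M | 0.250 M | one stirred flow tank at steady state, fed with the mixture as stated, mean residence time 1.0 h |  |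
| dusk | 0.25 M | 0.250 M | plug flow through a tube for 1.0 h, no back-mixing | 1.0 h |
| summer | 0.25 M | 0.250 M | everything together in a closed stirred flask, run for 1.0 h | 1.0 h |
| noon | 0.25 M (fed, over 1.00 h) | 0.250 M | a stirred flask in which substrate is dosed at a steady rate over 1.00 h without added volume, worked up at 1.0 h | 1.0 h |

- maple (time / min: double product / %, triple product / %, over-reaction product / %): 2.00: 0.6, 0.5, 1.3; 6.00: 3.4, 0.4, 0.1; 10.0: 4.1, 1.6, 2.2; 15.0: 7.0, 0.9, 3.5; 20.0: 6.9, 1.0, 7.3; 30.0: 6.5, 0.7, 9.6; 40.0: 4.9, 0, 12.6
- birch (time / min: double product / %, triple product / %, over-reaction product / %): 1.00: 2.1, 1.2, 0.2; 1.33: 2.8, 0.9, 0.8; 2.00: 2.3, 2.3, 0.4; 3.00: 4.9, 1.7, 0; 5.00: 6.8, 2.3, 0.8; 8.00: 12.9, 3.2, 3.0; 12.0: 18.5, 4.2, 8.5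

(standard deviation of a reading: 1 percentage point)

- the set-up with the highest share of double product in all that became double product or triple product or over-reaction product, at the outlet or at the end ("none" if the first two lie within 2 percentage points) (autumn / dusk / summer / noon / none)
- share of double product in all that became double product or triple product or over-reaction product, at the outlet or at the end, autumn
- share of double product in all that became double product or triple product or over-reaction product, at the outlet or at the end, dusk
- share of double product in all that became double product or triple product or over-reaction product, at the outlet or at the end, summer
- share of double product in all that became double product or triple product or over-reaction product, at the outlet or at the end, noon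

- the stated concentrations are those of everything mixed, before any reaction; amounts are the same in each set-up
- the feed brings no volume worth counting
- the earlier runs were made in a closed, stirred flask

In this reckoning double product of age a survives as e^(−ka), so a share is the mean of that survival over the ages present; triple product, read at 0.7% in maple at 30.0 min, is left aside. Autumn, a stirred tank, spreads ages exponentially with its residence time as mean, which gives 1/(1+Λ) = 22.5%. Noon, with double product taken as born steadily through the dose, spreads ages evenly, which gives (1−e^(−Λ))/Λ = 28.0%. The mean age alone, half the time, gives 17.8%, so the spread is worth 10 points. Summer holds maple's charges, and dusk, without back-mixing, repeats summer's history. Maple's share reads 28.0% at 40.0 min; carried to 1.0 h by k without further birth it gives 8.87%, and my reckoning sets summer and dusk somewhat above that for the new double product.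

What would bring noon and autumn within 2 points? In this reckoning their gap is 5.5 points at this Λ and 1.8 points at twice it. The scatter of 15.5% is less than that doubling, so my reckoning stays with noon.

The forecast gave noon, with 31% for noon, 24% for autumn and 18% for summer and dusk: “Dusk equals summer, since plug flow matches batch”.

The flask gives noon 29.2%, autumn 21.4%, and 12.5% for both summer and dusk, so noon stands highest.

    substrate + reagent → single product + by-product (k = 0.510 /M/min)
    reagent + single product → double product + by-product (k = 0.180 /M/min)
    reagent + double product ⇌ triple product + by-product (K = 0.340, k = 0.270 /M/min)
    double product → over-reaction product (k = 0.0600 /min)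

At 1.00 h in summer, double product is made at 0.343 of the rate at which it is used up, each step taken net. Over a further 0.500 h, the reading of k with e^(−ka) and no further birth reckons summer's share at 2.23%. The same summer flask read at 1.5 h shows a share of 3.34%.

The runs were generated by integration with made-up constants, and the scatter is random.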